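The X charged stays counted: at any moment it sits in X, D, L or Q, with one Q counted as two. I gave Z a ledger too, and assumed that each D costs one Z.

| flask | X | Z | temperature | remark | time |
|---|---|---|---|---|---|
| noon | 0.050 M | 0.024 M | −30 °C | run made earlier |  |
| autumn | 0.050 M | 0.036 M | 12 °C | run made earlier |  |
| dusk | 0.025 M | 0.0475 M | −30 °C | run made earlier |  |
| Thursday's | 0.050 M | 0.0475 M | 0 °C |  | 4.0 h |
| Tuesday's | 0.050 M | 0.0475 M | 50 °C |  | 4.0 h |
| Sunday's | 0.050 M | 0.0475 M | 25 °C |  | 4.0 h |
| Wednesday's | 0.050 M | 0.0475 M | −25 °C |  | 4.0 h |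

noon run (percent of the X charged)

| time / h | D / % | L / % | Q / % |
|---|---|---|---|
| 0.833 | 0.1 | 0.9 | 0 |
| 1.33 | 0.9 | 0.1 | 0.1 |
| 2.00 | 0.2 | 0.4 | 0.7 |
| 4.00 | 0.6 | 0 | 1.7 |
| 6.00 | 0.2 | 0.3 | 2.0 |
| 12.0 | 1.0 | 0 | 2.4 |

autumn run (percent of the X charged)

| time / min | D / % | L / % | Q / % |
|---|---|---|---|
| 6.00 | 1.0 | 1.5 | 2.4 |
| 12.0 | 3.9 | 2.3 | 4.3 |
| 15.0 | 2.9 | 2.8 | 4.4 |
| 30.0 | 5.8 | 5.0 | 8.4 |
| 40.0 | 6.9 | 6.5 | 10.9 |
| 80.0 | 11.4 | 12.6 | 17.4 |

dusk run (percent of the X charged)

| time / h | D / % | L / % | Q / % |
|---|---|---|---|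
| 0.833 | 0.6 | 0.2 | 0 |
| 1.33 | 0 | 0 | 0.5 |
| 3.00 | 1.6 | 0 | 0.7 |
| 6.00 | 0.4 | 0.2 | 0.6 |
| 12.0 | 0.3 | 0.5 | 1.5 |

(readings scatter by 0.5 percentage points)

- percentages count the X that a species holds: one Q counts as two
- the analysis behind the earlier runs scatters by 0.5 percentage points, standard deviation
- a reading or a percentage of D counts all its forms, free or not

1. the flask that comes out highest in share of D in all that became D or L or Q, or "all alike" when all lie within 1.5 percentage points (Thursday's / Tuesday's / Sunday's / Wednesday's / all alike)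
2. share of D in all that became D or L or Q, Thursday's
3. share of D in all that became D or L or Q, Tuesday's
4. share of D in all that became D or L or Q, Sunday's
5. share of D in all that became D or L or Q, Wednesday's

So I counted turnovers. In the new flasks 0.950 of Z stands against each X charged, and I call this Z charged per X charged the cover. With 0.0475 M of Z against 0.050 M of X, Z is the limiting reagent on paper. My bench rule, with all X reacted, each D costing one Z and nothing else taking Z, was that a flask has enough Z for its D while the cover exceeds the share of D among D, L and Q.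

The noon run's last D reads 1.0% against a scatter of 0.5 percentage points, so I took the share from the autumn run. At 80.0 min the autumn run read 27.5%. Full conversion at that share would draw 28.9% of the Z charged, so the rule passed.

But the rule counts Z spent on D, and no reading shows Z. Its border is a ratio: if another route took more than 71.0% of the Z charged, D could not reach that share. I reckoned Tuesday's near 27.5%, provided Z stayed inside that border.

The forecast gave 31% for Thursday's, 39% for Tuesday's, 35% for Sunday's and 21% for Wednesday's, and named Tuesday's: “I expect Tuesday's highest, with wide ranges”. Its Tuesday's figure stood above my 27.5%.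

The flasks gave 30.3% for Thursday's, 21.4% for Tuesday's, 25.5% for Sunday's and 22.5% for Wednesday's, so Thursday's came out highest.

    X + Z → D (k = 0.230 /M/min, Ea = 74.0 kJ/mol)
    X → L (k = 0.0100 /min, Ea = 87.0 kJ/mol)
    2 X → Q (k = 0.110 /M/min, Ea = 60.0 kJ/mol)
    Z + D ⇌ J, settled at all times (K = 56.0 /M, ΔH = −31.0 kJ/mol)
    Z → G (k = 0.0110 /min, Ea = 86.0 kJ/mol)
    (constants at 25 °C)

Just after the start of Tuesday's, Z → G used Z 1.4 times as fast as X + Z → D did. After 4.00 h Tuesday's held Z at 0% of its charge and G at 0.0368 M, which is 77.5% of the Z charged, beyond the 71.0% border. D in Tuesday's held 21.4% of the X charged, which took 22.5% of the Z charged. A neighbour of Tuesday's charged with 0.19 M of Z has a cover of 3.80. It spent 15.3% of its Z charged on D, and its share of D reached 58.1%.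

The earlier runs and the new flask are simulated with made-up constants.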